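**Retrosynthetic overview**
- The target is reached by late tigloylation at C8 of a 13-acetoxy-7(11)-en-12,6-olide, which comes from an α-methylene 12,6-lactone by acetoxyselenenylation and selenoxide elimination; the lactone comes from a C6/C12 diol, and the 4,5-epoxide from C6-hydroxyl-directed epoxidation.
- The strategy rests on the C6 carbinol (the lactone oxygen) standing next to C7, which carries the three-carbon C11(C12)(C13) branch on the ten-membered carbocycle C1–C10: a [2,3]-Wittig shift of a C6–O–C13 allyl ether makes C6–C7 and leaves C6–OH and a C11=C13 methylene.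
- Ring order: thirteen-membered ether (Williamson closure C6–O–C13), then ten-membered carbocycle (ring contraction), then epoxide, then γ-lactone.
- Seco chain: nerol gives C2–C6 with the Z C4=C5 alkene and C1 by cleavage of the remote alkene; anti-crotylboration sets C1/C10; hydroboration gives C8; methyl propiolate brings C7, C11 and C13; trans-hydroalumination/iodination and Stille hydroxymethylation add C12.

Key step: step 17

Remark: germacrane numbering is used throughout (C1 OAc, C4–C5 epoxide, C6 lactone O, C7=C11, C8 tiglate, C10 methyl, C12 lactone carbonyl, C13 CH2OAc); C7 is a stereocentre only in intermediates and ends sp2. PMB = 4-methoxybenzyl, TES = triethylsilyl, TBS = tert-butyldimethylsilyl.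

**Route**

Step 1
Reactants: 1 nerol
Product: 2 neryl PMB ether
Conditions: NaH, 4-methoxybenzyl chloride, Bu4NI (cat.), THF/DMF, 0 °C to rt
Reagents that add atoms: 4-methoxybenzyl chloride, COc1ccc(CCl)cc1
Why: Williamson etherification of the primary allylic alkoxide masks the future C6 oxygen as an ether that survives the hydride and organometallic steps and can be removed oxidatively, and the Z C4=C5 alkene is carried unchanged.

Step 2
Reactants: 2 neryl PMB ether
Product: 4 (4Z)-6-(PMB-oxy)-4-methylhex-4-enal, via remote epoxide 3 (not isolated)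
Conditions: mCPBA, NaHCO3, CH2Cl2, 0 °C; then H5IO6, THF/H2O, 0 °C
Reagents that add atoms: mCPBA, OOC(=O)c1cccc(Cl)c1
Why: Prilezhaev epoxidation should pick the remote, more electron-rich trisubstituted alkene (C4=C5 is deactivated by the allylic ether oxygen), and periodic acid cleaves the epoxide through the diol to the C1 aldehyde and acetone.

Step 3
Reactants: 4 (4Z)-6-(PMB-oxy)-4-methylhex-4-enal; 5 (E)-crotylboronic acid pinacol ester
Product: 7 (3R,4S,7Z)-9-(PMB-oxy)-3,7-dimethylnona-1,7-dien-4-ol, via pinacol borate ester 6 (not isolated)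
Conditions: (R)-TRIP (5 mol%), 4 Å MS, toluene, −30 °C; aqueous work-up
Reagents that add atoms: none
Why: Chiral phosphoric acid-catalysed crotylboration through a closed chair transition state turns the E geometry of the boronate into the 1,10-anti relationship, and the (R)-catalyst is expected to deliver the crotyl group to the Re face of the aldehyde, which sets C1 (S) and C10 (R).

Step 4
Reactants: 7 (3R,4S,7Z)-9-(PMB-oxy)-3,7-dimethylnona-1,7-dien-4-ol
Product: 8 C1 triethylsilyl ether of 7
Conditions: Et3SiCl, imidazole, DMAP (cat.), CH2Cl2, 0 °C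
Reagents that add atoms: chlorotriethylsilane, CC[Si](Cl)(CC)CC
Why: Silylation of the secondary alcohol, the TES group being chosen because it can later be removed in the presence of the hindered C8 TBS ether.

Step 5
Reactants: 8 C1 triethylsilyl ether of 7
Product: 10 (3R,4S,7Z)-9-(PMB-oxy)-3,7-dimethyl-4-(triethylsilyloxy)non-7-en-1-ol, via alkylborane 9 (not isolated)
Conditions: 9-BBN, THF, 0 °C to rt; then NaOH, H2O2, 0 °C
Reagents that add atoms: hydrogen peroxide, OO
Why: Anti-Markovnikov hydroboration–oxidation with 9-BBN reacts only at the terminal vinyl group and leaves the trisubstituted C4=C5 alkene, placing the hydroxyl on C8.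

Step 6
Reactants: 10 (3R,4S,7Z)-9-(PMB-oxy)-3,7-dimethyl-4-(triethylsilyloxy)non-7-en-1-ol
Product: 11 (3R,4S,7Z)-9-(PMB-oxy)-3,7-dimethyl-4-(triethylsilyloxy)non-7-enal
Conditions: Dess–Martin periodinane, NaHCO3, CH2Cl2, 0 °C to rt
Reagents that add atoms: none
Why: Dess–Martin oxidation gives the C8 aldehyde under buffered conditions that neither cleave the silyl ether nor touch C10, which is beta to the carbonyl.

Step 7
Reactants: 11 (3R,4S,7Z)-9-(PMB-oxy)-3,7-dimethyl-4-(triethylsilyloxy)non-7-enal; 12 methyl propiolate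
Product: 14 methyl (6R,7S,10Z)-4-hydroxy-12-(PMB-oxy)-6,10-dimethyl-7-(triethylsilyloxy)dodec-10-en-2-ynoate (both C8 epimers), via lithium methyl propiolate 13 (not isolated)
Conditions: LiN(iPr)2, 12, THF, −78 °C; then 11, −78 °C; NH4Cl (aq)
Reagents that add atoms: none
Why: 1,2-Addition of the lithium acetylide to the aldehyde forms C7–C8 and brings in C7, C11 and C13 (as the ester); the C8 epimers are converged in steps 8 and 9.

Step 8
Reactants: 14 propargylic alcohol (C8 epimers)
Product: 15 methyl (6R,7S,10Z)-12-(PMB-oxy)-6,10-dimethyl-4-oxo-7-(triethylsilyloxy)dodec-10-en-2-ynoate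
Conditions: Dess–Martin periodinane, NaHCO3, CH2Cl2, 0 °C
Reagents that add atoms: none
Why: Dess–Martin oxidation of the propargylic alcohol gives the ynone so that C8 can be set by reagent control.

Step 9
Reactants: 15 ynone
Product: 17 methyl (4S,6R,7S,10Z)-4-hydroxy-12-(PMB-oxy)-6,10-dimethyl-7-(triethylsilyloxy)dodec-10-en-2-ynoate, via B-alkoxy-9-BBN borinate 16 (not isolated)
Conditions: (S)-Alpine-Borane, THF (concentrated), rt; then ethanolamine
Reagents that add atoms: none
Why: Midland reduction transfers the pinanyl hydride through a boat-like six-membered transition state with the slim alkynyl group in the hindered position, so the (S)-reagent should give the (8S) propargylic alcohol.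

Step 10
Reactants: 17 (8S)-propargylic alcohol
Product: 19 methyl (2Z,4S,6R,7S,10Z)-4-hydroxy-2-iodo-12-(PMB-oxy)-6,10-dimethyl-7-(triethylsilyloxy)dodeca-2,10-dienoate, via cyclic vinylalanate 18 (not isolated)
Conditions: NaAlH2(OCH2CH2OCH3)2 (Red-Al), THF, −72 °C; then I2, THF, −72 to −20 °C
Reagents that add atoms: iodine, II
Why: trans-Hydroalumination of the γ-hydroxy ynoate delivers hydride from the C8 alkoxyaluminate to C7 and leaves aluminium on C11 in a five-membered chelate, and iodinolysis with retention gives the iodo enoate with the ester (C13) trans to C8, the ester being untouched at this temperature.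

Step 11
Reactants: 19 (Z)-iodo enoate; 20 (tributylstannyl)methanol
Product: 21 methyl (2E,4S,6R,7S,10Z)-4-hydroxy-2-(hydroxymethyl)-12-(PMB-oxy)-6,10-dimethyl-7-(triethylsilyloxy)dodeca-2,10-dienoate
Conditions: Pd2(dba)3 (zerovalent palladium, cat.), AsPh3, CuI, NMP, 50 °C
Reagents that add atoms: none
Why: Stille coupling of the α-iodo enoate with the hydroxymethylstannane proceeds with retention of alkene geometry and installs C12 as CH2OH cis to C8.

Step 12
Reactants: 21 diol ester
Product: 22 8,12-bis-TBS ether of 21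
Conditions: TBSOTf, 2,6-lutidine, CH2Cl2, −78 to 0 °C
Reagents that add atoms: tert-butyldimethylsilyl triflate, CC(C)(C)[Si](C)(C)OS(=O)(=O)C(F)(F)F
Why: Silyl triflate silylation protects the secondary C8 and primary C12 hydroxyls in one operation, while the C1 TES ether stays as the more labile group for later differentiation.

Step 13
Reactants: 22 8,12-bis-TBS ester
Product: 23 C13 allylic alcohol
Conditions: iBu2AlH, CH2Cl2, −78 °C; Rochelle salt work-up
Reagents that add atoms: none
Why: 1,2-Selective hydride reduction of the conjugated ester frees C13 as the only hydroxyl of the molecule, so no protecting-group step is needed to single it out.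

Step 14
Reactants: 23 C13 allylic alcohol
Product: 24 C13 allylic chloride
Conditions: N-chlorosuccinimide, Me2S, CH2Cl2, −20 to 0 °C
Reagents that add atoms: N-chlorosuccinimide, O=C1CCC(=O)N1Cl
Why: Corey–Kim chlorination converts the primary allylic alcohol to the chloride by SN2 on the alkoxysulfonium salt without allylic transposition and without harming silyl or PMB ethers.

Step 15
Reactants: 24 C13 allylic chloride
Product: 25 seco chloro alcohol (C6–OH, C13–Cl)
Conditions: DDQ, CH2Cl2/pH 7 buffer, 0 °C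
Reagents that add atoms: none
Why: Oxidative PMB cleavage by DDQ (benzylic hydride abstraction, then hydrolysis) frees the C6 alcohol and leaves the silyl ethers and the allylic chloride intact.

Step 16
Reactants: 25 seco chloro alcohol
Product: 26 thirteen-membered diallyl ether (1S,8S,10R; Z C4=C5; C13 trans to C8 on C7=C11; 1-OTES, 8-OTBS, 12-OTBS)
Conditions: NaH, NaI (cat.), THF, slow addition at high dilution, reflux
Reagents that add atoms: none
Why: Intramolecular Williamson etherification (SN2 of the C6 alkoxide at the primary allylic C13 chloride) closes the thirteen-membered ring under high dilution, with both alkenes and the three stereocentres as spectators.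

Step 17
Reactants: 26 thirteen-membered diallyl ether
Product: 28 ten-membered C6 alcohol (1S,6R,7S,8S,10R) with the C11(=C13H2)–C12H2OTBS branch on C7, via C6-lithiated ether 27 (not isolated)
Conditions: n-BuLi, THF, −78 to −20 °C; NH4Cl (aq)
Reagents that add atoms: none
Why: n-BuLi removes a C6 proton (alpha to the ether oxygen and allylic to the Z C4=C5 alkene) and the oxyallyl anion 27 undergoes a concerted suprafacial [2,3]-Wittig shift through a five-membered envelope in which C6 bonds to C7 while O–C13 breaks and the alkene moves to C11=C13. The closest known reaction type is the transannular [2,3]-Wittig ring contraction of thirteen-membered diallyl ethers to ten-membered homoallylic alcohols. The ten-membered carbocycle C1–C10 is closed by contraction, the C6–C7 bond forming across the preformed macrocycle and not by an end-to-end cyclisation. C7 should be set by attack of the carbanion anti to the allylic C8–O bond, with C8–H eclipsing the alkene because the cis C12 arm enforces that rotamer, and C6 should be set relative to C7 by the trans C13/C8 alkene geometry, which puts the C5 vinyl group exo on the envelope and gives the 6,7-anti (trans) product. The step needs lithiation at C6 and not at C13 or C12: C6–H sits on an unhindered CH2 next to a CH= carbon, whereas C13 and C12 both hang on the fully substituted C11 beside the bulky silyl ether, and the low temperature holds back the [1,2]-shift.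

Step 18
Reactants: 28 ten-membered C6 alcohol
Product: 29 (4R,5S)-4,5-epoxy C6 alcohol
Conditions: VO(acac)2 (cat.), tBuOOH, CH2Cl2, 0 °C
Reagents that add atoms: tert-butyl hydroperoxide, CC(C)(C)OO
Why: Hydroxyl-directed vanadium-catalysed epoxidation delivers oxygen from the C6 vanadate ester to the alkene face it reaches with a small O–C6–C5=C4 dihedral while C7 lies on the other face, which should give the cis-epoxy alcohol as medium-ring Z-cycloalkenols do, and the allylic trisubstituted alkene reacts much faster than the homoallylic C11=C13.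

Step 19
Reactants: 29 epoxy alcohol
Product: 30 epoxy triol (C1, C6, C12 hydroxyls free; 8-OTBS)
Conditions: HF·pyridine, pyridine, THF, 0 °C to rt
Reagents that add atoms: none
Why: Buffered fluoride cleaves the primary allylic TBS ether (C12) and the secondary TES ether (C1) much faster than the hindered secondary TBS ether at C8, and the pyridine buffer spares the epoxide.

Step 20
Reactants: 30 epoxy triol
Product: 33 α-methylene 12,6-lactone (1-OH; 8-OTBS), via hydroxy enal 31 (not isolated), via lactol 32 (not isolated)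
Conditions: MnO2 (activated), CH2Cl2, rt
Reagents that add atoms: none
Why: MnO2 oxidises only the primary allylic C12 alcohol to enal 31, the C6 hydroxyl closes lactol 32 (5-exo hemiacetal formation) and this is oxidised on to the γ-lactone, an oxidative lactonisation of a 2-methylene-1,4-diol that leaves the non-allylic C1 alcohol alone.

Step 21
Reactants: 33 α-methylene lactone
Product: 34 1-acetate of 33
Conditions: Ac2O, pyridine, DMAP (cat.), CH2Cl2, 0 °C to rt
Reagents that add atoms: acetic anhydride, CC(=O)OC(C)=O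
Why: Acylation of the only free hydroxyl installs the C1 acetate.

Step 22
Reactants: 34 α-methylene lactone 1-acetate
Product: 37 13-acetoxy-7(11)-en-12,6-olide (8-OTBS), via acetoxy selenide 35 (not isolated), via selenoxide 36 (not isolated)
Conditions: PhSeBr, AgOAc, NaOAc, CH2Cl2/AcOH, 0 °C to rt; then H2O2 (30%), pyridine, 0 °C to rt
Reagents that add atoms: silver acetate, CC(=O)[O-].[Ag+]
Why: Acetoxyselenenylation of the enoate alkene puts PhSe on C11 (alpha) and acetate on C13 (beta), the selenium entering anti to C8 and so cis to H7, and the selenoxide then undergoes syn-elimination toward H7 and away from the oxygen-bearing C13 (allylic acetate synthesis by oxyselenenylation–selenoxide elimination), which moves the alkene to C7=C11.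

Step 23
Reactants: 37 13-acetoxy butenolide
Product: 38 8-hydroxy-13-acetoxy butenolide
Conditions: HF·pyridine, pyridine, THF, 0 °C to rt
Reagents that add atoms: none
Why: Fluoride desilylation of the last TBS ether under buffered, non-basic conditions that avoid acetyl migration and translactonisation to the C8 oxygen.

Step 24
Reactants: 38 8-hydroxy-13-acetoxy butenolide
Product: 39 target
Conditions: tigloyl chloride, Et3N, DMAP, CH2Cl2, 0 °C to rt
Reagents that add atoms: tigloyl chloride, C/C=C(\C)C(Cl)=O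
Why: DMAP-catalysed acylation of the C8 alcohol with the acid chloride gives the tiglate, whose E alkene is the stable isomer and is kept.

**Compound list**
1 | nerol | CC(C)=CCC/C(C)=C\CO | starting material
2 | neryl PMB ether | CC(C)=CCC/C(C)=C\COCc1ccc(OC)cc1 | intermediate
3 | 6,7-epoxyneryl PMB ether (racemic at the epoxide carbon) | CC1(C)OC1CC/C(C)=C\COCc1ccc(OC)cc1 | intermediate
4 | (4Z)-6-(PMB-oxy)-4-methylhex-4-enal | O=CCC/C(C)=C\COCc1ccc(OC)cc1 | intermediate
5 | (E)-crotylboronic acid pinacol ester | C/C=C/CB1OC(C)(C)C(C)(C)O1 | starting material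
6 | pinacol borate ester of 7 | C=C[C@@H](C)[C@@H](OB1OC(C)(C)C(C)(C)O1)CC/C(C)=C\COCc1ccc(OC)cc1 | intermediate
7 | (3R,4S,7Z)-9-(PMB-oxy)-3,7-dimethylnona-1,7-dien-4-ol | C=C[C@@H](C)[C@@H](O)CC/C(C)=C\COCc1ccc(OC)cc1 | intermediate
8 | C1 triethylsilyl ether of 7 | C=C[C@@H](C)[C@@H](O[Si](CC)(CC)CC)CC/C(C)=C\COCc1ccc(OC)cc1 | intermediate
9 | B-alkyl-9-BBN adduct of 8 (boron on C8) | B1(CC[C@@H](C)[C@@H](O[Si](CC)(CC)CC)CC/C(C)=C\COCc2ccc(OC)cc2)C2CCCC1CCC2 | intermediate
10 | (3R,4S,7Z)-9-(PMB-oxy)-3,7-dimethyl-4-(triethylsilyloxy)non-7-en-1-ol | OCC[C@@H](C)[C@@H](O[Si](CC)(CC)CC)CC/C(C)=C\COCc1ccc(OC)cc1 | intermediate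
11 | (3R,4S,7Z)-9-(PMB-oxy)-3,7-dimethyl-4-(triethylsilyloxy)non-7-enal | O=CC[C@@H](C)[C@@H](O[Si](CC)(CC)CC)CC/C(C)=C\COCc1ccc(OC)cc1 | intermediate
12 | methyl propiolate | C#CC(=O)OC | starting material
13 | lithium methyl propiolate | [Li]C#CC(=O)OC | intermediate
14 | methyl (6R,7S,10Z)-4-hydroxy-12-(PMB-oxy)-6,10-dimethyl-7-(triethylsilyloxy)dodec-10-en-2-ynoate (both C8 epimers) | COC(=O)C#CC(O)C[C@@H](C)[C@@H](O[Si](CC)(CC)CC)CC/C(C)=C\COCc1ccc(OC)cc1 | intermediate
15 | methyl (6R,7S,10Z)-12-(PMB-oxy)-6,10-dimethyl-4-oxo-7-(triethylsilyloxy)dodec-10-en-2-ynoate | COC(=O)C#CC(=O)C[C@@H](C)[C@@H](O[Si](CC)(CC)CC)CC/C(C)=C\COCc1ccc(OC)cc1 | intermediate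
16 | B-alkoxy-9-BBN borinate of 17 | COC(=O)C#C[C@@H](OB1C2CCCC1CCC2)C[C@@H](C)[C@@H](O[Si](CC)(CC)CC)CC/C(C)=C\COCc1ccc(OC)cc1 | intermediate
17 | methyl (4S,6R,7S,10Z)-4-hydroxy-12-(PMB-oxy)-6,10-dimethyl-7-(triethylsilyloxy)dodec-10-en-2-ynoate | COC(=O)C#C[C@@H](O)C[C@@H](C)[C@@H](O[Si](CC)(CC)CC)CC/C(C)=C\COCc1ccc(OC)cc1 | intermediate
18 | sodium cyclic vinylalanate (Al on C11, chelated to the C8 oxygen) | [Na+].COCCO[Al-]1(OCCOC)O[C@@H](C[C@@H](C)[C@@H](O[Si](CC)(CC)CC)CC/C(C)=C\COCc2ccc(OC)cc2)C=C1C(=O)OC | intermediate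
19 | methyl (2Z,4S,6R,7S,10Z)-4-hydroxy-2-iodo-12-(PMB-oxy)-6,10-dimethyl-7-(triethylsilyloxy)dodeca-2,10-dienoate | COC(=O)/C(I)=C/[C@@H](O)C[C@@H](C)[C@@H](O[Si](CC)(CC)CC)CC/C(C)=C\COCc1ccc(OC)cc1 | intermediate
20 | (tributylstannyl)methanol | CCCC[Sn](CCCC)(CCCC)CO | starting material
21 | methyl (2E,4S,6R,7S,10Z)-4-hydroxy-2-(hydroxymethyl)-12-(PMB-oxy)-6,10-dimethyl-7-(triethylsilyloxy)dodeca-2,10-dienoate | COC(=O)/C(CO)=C/[C@@H](O)C[C@@H](C)[C@@H](O[Si](CC)(CC)CC)CC/C(C)=C\COCc1ccc(OC)cc1 | intermediate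
22 | 8,12-bis-TBS ether of 21 | COC(=O)/C(CO[Si](C)(C)C(C)(C)C)=C/[C@@H](O[Si](C)(C)C(C)(C)C)C[C@@H](C)[C@@H](O[Si](CC)(CC)CC)CC/C(C)=C\COCc1ccc(OC)cc1 | intermediate
23 | C13 allylic alcohol (C13 trans to C8; 1-OTES, 8-OTBS, 12-OTBS, 6-OPMB) | OC/C(CO[Si](C)(C)C(C)(C)C)=C/[C@@H](O[Si](C)(C)C(C)(C)C)C[C@@H](C)[C@@H](O[Si](CC)(CC)CC)CC/C(C)=C\COCc1ccc(OC)cc1 | intermediate
24 | C13 allylic chloride | ClC/C(CO[Si](C)(C)C(C)(C)C)=C/[C@@H](O[Si](C)(C)C(C)(C)C)C[C@@H](C)[C@@H](O[Si](CC)(CC)CC)CC/C(C)=C\COCc1ccc(OC)cc1 | intermediate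
25 | seco chloro alcohol (C6–OH, C13–Cl) | ClC/C(CO[Si](C)(C)C(C)(C)C)=C/[C@@H](O[Si](C)(C)C(C)(C)C)C[C@@H](C)[C@@H](O[Si](CC)(CC)CC)CC/C(C)=C\CO | intermediate
26 | thirteen-membered diallyl ether C6–O–C13 (1S,8S,10R) | C1/C(C)=C\COC/C(CO[Si](C)(C)C(C)(C)C)=C/[C@@H](O[Si](C)(C)C(C)(C)C)C[C@@H](C)[C@@H](O[Si](CC)(CC)CC)C1 | intermediate
27 | C6-lithiated ether | C1/C(C)=C\C([Li])OC/C(CO[Si](C)(C)C(C)(C)C)=C/[C@@H](O[Si](C)(C)C(C)(C)C)C[C@@H](C)[C@@H](O[Si](CC)(CC)CC)C1 | intermediate
28 | ten-membered C6 alcohol with C7 alkenyl branch (1S,6R,7S,8S,10R) | C1/C(C)=C\[C@@H](O)[C@H](C(=C)CO[Si](C)(C)C(C)(C)C)[C@@H](O[Si](C)(C)C(C)(C)C)C[C@@H](C)[C@@H](O[Si](CC)(CC)CC)C1 | intermediate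
29 | 4,5-epoxy C6 alcohol (1S,4R,5S,6S,7S,8S,10R) | C1[C@@]2(C)O[C@H]2[C@@H](O)[C@H](C(=C)CO[Si](C)(C)C(C)(C)C)[C@@H](O[Si](C)(C)C(C)(C)C)C[C@@H](C)[C@@H](O[Si](CC)(CC)CC)C1 | intermediate
30 | epoxy triol (1-, 6-, 12-OH; 8-OTBS) | C1[C@@]2(C)O[C@H]2[C@@H](O)[C@H](C(=C)CO)[C@@H](O[Si](C)(C)C(C)(C)C)C[C@@H](C)[C@@H](O)C1 | intermediate
31 | hydroxy enal (C12 aldehyde) | C1[C@@]2(C)O[C@H]2[C@@H](O)[C@H](C(=C)C=O)[C@@H](O[Si](C)(C)C(C)(C)C)C[C@@H](C)[C@@H](O)C1 | intermediate
32 | lactol (C12 hemiacetal, either anomer) | C1[C@@]2(C)O[C@H]2[C@H]2OC(O)C(=C)[C@@H]2[C@@H](O[Si](C)(C)C(C)(C)C)C[C@@H](C)[C@@H](O)C1 | intermediate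
33 | α-methylene 12,6-lactone, trans-fused (1-OH; 8-OTBS) | C1[C@@]2(C)O[C@H]2[C@H]2OC(=O)C(=C)[C@@H]2[C@@H](O[Si](C)(C)C(C)(C)C)C[C@@H](C)[C@@H](O)C1 | intermediate
34 | 1-acetate of 33 | C1[C@@]2(C)O[C@H]2[C@H]2OC(=O)C(=C)[C@@H]2[C@@H](O[Si](C)(C)C(C)(C)C)C[C@@H](C)[C@@H](OC(C)=O)C1 | intermediate
35 | 13-acetoxy-11-phenylseleno lactone (Se cis to H7) | C1[C@@]2(C)O[C@H]2[C@H]2OC(=O)[C@@](COC(C)=O)([Se]c3ccccc3)[C@@H]2[C@@H](O[Si](C)(C)C(C)(C)C)C[C@@H](C)[C@@H](OC(C)=O)C1 | intermediate
36 | selenoxide of 35 | C1[C@@]2(C)O[C@H]2[C@H]2OC(=O)[C@@](COC(C)=O)([Se](=O)c3ccccc3)[C@@H]2[C@@H](O[Si](C)(C)C(C)(C)C)C[C@@H](C)[C@@H](OC(C)=O)C1 | intermediate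
37 | 1,13-diacetoxy-4,5-epoxy-8-(TBS-oxy)germacr-7(11)-en-12,6-olide (1S,4R,5S,6S,8S,10R) | C1[C@@]2(C)O[C@H]2[C@H]2OC(=O)C(COC(C)=O)=C2[C@@H](O[Si](C)(C)C(C)(C)C)C[C@@H](C)[C@@H](OC(C)=O)C1 | intermediate
38 | 8-hydroxy analogue of 37 | C1[C@@]2(C)O[C@H]2[C@H]2OC(=O)C(COC(C)=O)=C2[C@@H](O)C[C@@H](C)[C@@H](OC(C)=O)C1 | intermediate
39 | CNP0287840.1 (1,13-diacetoxy-4,5-epoxy-8-tigloyloxygermacr-7(11)-en-12,6-olide) | C/C=C(\C)C(=O)O[C@H]1C[C@@H](C)[C@@H](OC(C)=O)CC[C@@]2(C)O[C@H]2[C@H]2OC(=O)C(COC(C)=O)=C12 | target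

**Step count and risks**

Total: 24 steps. Longest linear sequence: 24 steps from nerol (5, 12 and 20 are bought).

Steps most likely to fail:

1. Step 17 ([2,3]-Wittig contraction). What may go wrong: lithiation at C13 or C12 in place of C6 (followed by the other [2,3] mode, a [1,2]-shift or loss of the C8 silyloxy group), or C–C bond formation on the wrong face of C7=C11 so that C6 comes out epimeric. Fallback: the same C6–C7 bond is made by an intramolecular Nozaki–Hiyama allylation. It sets out from 25: MnO2 oxidises the C6 allylic alcohol to the Z-enal chloride F1, and CrCl2 with NaI in THF at high dilution turns the C13 chloride into the allylchromium, which adds through its gamma carbon C7 to the C6 aldehyde in a chair transition state. This forms C6–C7, the C6 hydroxyl and the C11=C13 methylene with anti selectivity and comes back to the route at 28.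

2. Step 22 (acetoxyselenenylation and selenoxide elimination). What may go wrong: sluggish selenenylation of the electron-poor alkene, acid-induced opening of the 4,5-epoxide during the addition, or addition on the face trans to H7 so that the syn-elimination cannot reach C7. Fallback from 34: OsO4 (cat.) with N-methylmorpholine N-oxide dihydroxylates the exocyclic alkene from the H7 face to give the 11,13-diol F2; Ac2O/pyridine acetylates only the primary C13 hydroxyl to give the 11-hydroxy 13-acetate F3; Burgess reagent in warm toluene then dehydrates the tertiary C11 alcohol by syn-elimination toward the cis H7 and comes back at 37.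

3. Step 18 (directed epoxidation). What may go wrong: oxygen delivery to the other alkene face (trans-epoxy alcohol), or competing epoxidation of the homoallylic C11=C13 alkene. Fallback from 28: the alkene is carried on and the epoxide is installed by halohydrin closure, which inverts the facial outcome of electrophilic attack. HF·pyridine gives the alkene triol F4, MnO2 gives the alkene α-methylene lactone F5, and Ac2O/pyridine gives its 1-acetate F6. NBS in THF/H2O then adds bromine to C5 on the exposed alkene face with water entering C4 from the other face to give bromohydrin F7, and K2CO3 in MeCN closes the epoxide by backside displacement at C5, coming back at 34.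

**Further compounds**
F1 | step 17 | Z-enal chloride (C6 aldehyde, C13 chloride) | ClC/C(CO[Si](C)(C)C(C)(C)C)=C/[C@@H](O[Si](C)(C)C(C)(C)C)C[C@@H](C)[C@@H](O[Si](CC)(CC)CC)CC/C(C)=C\C=O
F2 | step 22 | 11,13-diol of 34 (11-OH cis to H7) | C1[C@@]2(C)O[C@H]2[C@H]2OC(=O)[C@](O)(CO)[C@@H]2[C@@H](O[Si](C)(C)C(C)(C)C)C[C@@H](C)[C@@H](OC(C)=O)C1
F3 | step 22 | 11-hydroxy 13-acetate | C1[C@@]2(C)O[C@H]2[C@H]2OC(=O)[C@](O)(COC(C)=O)[C@@H]2[C@@H](O[Si](C)(C)C(C)(C)C)C[C@@H](C)[C@@H](OC(C)=O)C1
F4 | step 18 | alkene triol (1-, 6-, 12-OH; 8-OTBS; Z C4=C5) | C1/C(C)=C\[C@@H](O)[C@H](C(=C)CO)[C@@H](O[Si](C)(C)C(C)(C)C)C[C@@H](C)[C@@H](O)C1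
F5 | step 18 | alkene α-methylene 12,6-lactone (1-OH) | C1/C(C)=C\[C@H]2OC(=O)C(=C)[C@@H]2[C@@H](O[Si](C)(C)C(C)(C)C)C[C@@H](C)[C@@H](O)C1
F6 | step 18 | 1-acetate of F5 | C1/C(C)=C\[C@H]2OC(=O)C(=C)[C@@H]2[C@@H](O[Si](C)(C)C(C)(C)C)C[C@@H](C)[C@@H](OC(C)=O)C1
F7 | step 18 | 5-bromo-4-hydroxy bromohydrin | C1[C@@](C)(O)[C@H](Br)[C@H]2OC(=O)C(=C)[C@@H]2[C@@H](O[Si](C)(C)C(C)(C)C)C[C@@H](C)[C@@H](OC(C)=O)C1
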